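## Structural features

The target is a 2,3-dihydro-1-benzofuran-6(5H)-one in which a dihydrofuran (O1, C2, C3, C3a, C7a) shares the C3a–C7a bond with a cyclohexa-2,4-dienone (C3a=C4, C7=C7a, C6=O, sp3 C5). Because O1 is attached to C7a, the array O1–C7a=C7–C6=O is a vinylogous ester and the carbocycle is a dearomatised resorcinol. C2 bears the 3,4,5-trimethoxyphenyl group and the adjacent C3 a methyl group; the two are trans and both centres are S. The third centre, C5, is quaternary (allyl, methoxy, C4, C6), is also S, and lies two sp2 carbons away from C3, so the C2/C3 pair cannot be relied on to direct it. Sensitive features are the dienone that cannot aromatise (allyl shifts on heating, cycloaddition dimers, ketol shifts in base), the benzylic C2–O1 bond (ionisation in acid would scramble C2), the terminal alkene (which rules out a late hydrogenation) and the aryl methyl ethers. The difficulty is twofold: the absolute and trans-relative configuration of C2 and C3, and the oxygenated quaternary C5 that has to be created together with the dienone at the end. The key step exploits the bond between C3 and the fused arene carbon C3a together with the one-carbon branch on C3: the ring O1–C2–C3–C3a–C7a is the pyranone ring of a 2-arylchroman-4-one from which the carbonyl carbon has been pushed out onto C3.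

## Logic of the disconnections

19 ⇒ 18. The O–CH3 bond on the C5 oxygen is cut. Alkylation at oxygen cannot disturb the quaternary centre, so the ether is best made last, and the C5 problem shrinks to one C–O bond. The forward step needs a methylation that is neither strongly basic nor hot.

18 ⇒ 17. The C5–O bond is cut and the dienone returns to a phenol with its hydroxyl on C6. Every earlier step then runs on a stable arene and one stereocentre disappears. The forward step must deliver oxygen to C5 and not to C7 or C3a. It has no facial control, so both configurations at C5 will form and the wanted one has to be separated.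

17 ⇒ 16. The O–benzyl bond is cut. The phenol must be masked through the catalytic arylation, the oxidative rearrangement and the hydride steps, and as an ether oxygen para to the migrating carbon it assists the key step. The forward cleavage must work without hydrogen because of the allyl group.

16 ⇒ 14 + 15. The bond between C5 and the allyl CH2 is cut. An alkene would not survive the electrophilic iodine reagent or the divalent palladium catalyst, whereas a bromine atom does and marks C5 from the first aromatic substitution onwards. The forward coupling must not move the double bond into conjugation.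

14 ⇒ 13 ⇒ 12 ⇒ 11. The C3 methyl group is traced back to a C3 ester by exchanging its C–H bonds for C–O bonds. This brings no simplification in itself, but the ester is what the key step leaves behind and it lets C3 settle trans. The forward steps must not hold the ester enolate long enough for O1 to be expelled from C2, and the hydride displacement must substitute without eliminating.

11 ⇒ 8 (through 10 and 9). The C3–C3a bond is cut and C3a is rejoined to the ester carbon, which re-expands the ring to a six-membered ketone. Two adjacent stereocentres become one, and 8 belongs to a class with reliable catalytic asymmetric entries. The forward step requires the ring A carbon to migrate anti to the leaving group in preference to every other pathway open to the C3 iodane.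

8 ⇒ 6 + 7. The C2–aryl bond is cut. The single stereocentre needed before the key step is then set by a catalyst, and the electron-rich aryl group arrives after the bromination that it would not have survived. The forward step needs face selection and tolerance of the C–Br bond.

6 ⇒ 4 (through 5). O1–C2 and C2–C3 are cut, which removes the one carbon that an amide acetal can supply and leaves a simple methyl ketone. The forward step must close the pyranone through the free ortho hydroxyl without disturbing the bromide or the benzyl ether.

4 ⇒ 3 ⇒ 1 + 2. The C–Br bond is cut first, then the O–benzyl bond. In the forward direction the benzyl group goes on before bromine, so that the one free, chelated hydroxyl directs bromine para to itself and the position between the two oxygens stays untouched.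

## Other disconnections considered

Alternative 1: Four bonds of the carbocycle (C3a–C4, C6–C7, C3a–C7a, C5–C6) are removed at once. This leads to the acyclic diazo enone A1 and ethoxyethyne A2. O1–C7a would be closed afterwards: once the silyl group is off, the C2 oxygen displaces ethoxide from the vinylogous ester of the annulation product A3.
- Forward key step: Wolff rearrangement of A1 shifts the alkenyl group to the carbene carbon (C3a–C4) and gives a vinylketene. Its cycloaddition with A2 forms C6–C7 and C3a–C7a. Opening of the cyclobutenone (4π) and closure of the dienylketene (6π) then form C5–C6 and give A3.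
- In favour: the dienone appears in its final oxidation state with both C5 substituents in place, so neither a phenol oxidation nor the methylation of a tertiary alcohol is needed. On this point it is the better plan. It is also convergent, so its longest linear sequence could be shorter.
- Against: C5 is created in the electrocyclisation with only the remote side chain as bias, so on C5 it is the equal of the chosen plan and no better. A1 combines a diazo ketone, an enol ether and a terminal alkene and needs a stereoselective synthesis of its own. The usual driving force of this annulation, tautomerisation to a phenol, is absent because C5 is quaternary. Dienones such as A3 reopen to dienylketenes under light, so a photochemical Wolff step would endanger the product.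
- Comparison: structurally it builds the hard ring directly. Mechanistically, a four-event pericyclic cascade ending on a fully substituted terminus has less direct analogy than a single 1,2-shift on a flavanone. The chosen plan is the more certain; the alternative is the more direct on paper.

Alternative 2: O1–C2 and C2–C3 are cut, which takes C2 and its aryl group out as a one-carbon unit. This leads to the ortho-quinone methide A4 and the benzylic sulfonium salt A5 of an enantiopure sulfide (the enantiomer that delivers the 2S,3S series).
- Forward key step: a mild carbonate base releases A4 in the flask and deprotonates A5 to its ylide. The ylide carbon adds to C3 (C2–C3) and the phenoxide displaces the sulfide (O1–C2), which closes the dihydrofuran and gives A6.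
- In favour: the ring and both stereocentres form in one step, trans by anti closure of the betaine. The allyl group is present from the start, so no tin reagent is needed. The silyl ether falls to fluoride, which is milder than a Lewis-acid debenzylation. On step economy and on the unmasking of the phenol it is the better plan.
- Against: absolute control rests on a stoichiometric chiral sulfide with an aryl-stabilised ylide and an alkylidene quinone methide, a pairing with less support than ester- or ketone-stabilised ylides. A4 can tautomerise to a vinylphenol or dimerise. The enantiomer of the sulfide needed in A5 would have to be established.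
- Comparison: desilylation of A6 gives 17, so the endgame and the C5 problem are identical (equal). The chosen plan is longer, but it takes its absolute configuration from a catalytic step with close analogy and its trans relationship from a stereospecific shift.

Alternative 3: The C5–O bond is cut with the oxygen tethered to the ring as the carboxylate of the phenol acid A7.
- Forward key step: a C2-symmetric chiral aryl iodide is oxidised in the flask by a peracid to the trivalent iodine species. This binds the phenol oxygen, and the carboxylate attacks C5 to close the five-membered spirolactone A8 on the new 2,4-dienone.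
- In favour: the tether reaches only C5, and the catalyst, not the distant C2/C3 pair, chooses the face. This is the one stereocentre the chosen plan cannot control, and here the alternative is clearly the better.
- Against: A8 has a lactone where the target has methoxy and allyl. Reaching the target needs lactone opening, O-methylation of the tertiary alcohol (the same problem as in the chosen plan, equal), reduction of the chain terminus next to a dienone carbonyl, and dehydration to the alkene. That is about four further steps on the most fragile intermediate.
- Comparison: both plans end with a hypervalent iodine dearomatisation, and A7 could itself be reached from 14, so the two share their structural basis. The alternative trades the loss of material to the unwanted C5 configuration for a longer and chemoselectively harder endgame. If the separation at C5 proved impractical, it would become the better plan.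

Key step: step 5

Assumption: the (R)-configured tert-butyl pyridine-oxazoline ligand is taken to deliver the aryl group to the face of 6 that gives (2S)-8, by analogy with the face preference of the (S)-ligand with cyclic enones. If the sense were the reverse, the (S)-ligand would be used and nothing else would change.

## Route

Step 1
Reactants: 1 2,4-dihydroxyacetophenone; 2 benzyl bromide
Product: 3 1-[4-(benzyloxy)-2-hydroxyphenyl]ethanone
Conditions: K2CO3 (1.1 equiv), acetone, reflux
Reagents that add atoms: none
Why: Williamson ether synthesis; the 2-hydroxyl is hydrogen-bonded to the acetyl carbonyl and much less reactive, so alkylation should stop at O4.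

Step 2
Reactants: 3 1-[4-(benzyloxy)-2-hydroxyphenyl]ethanone
Product: 4 1-[4-(benzyloxy)-5-bromo-2-hydroxyphenyl]ethanone
Conditions: NBS (1.0 equiv), MeCN, 0 °C to rt
Reagents that add atoms: N-bromosuccinimide, O=C1CCC(=O)N1Br
Why: Electrophilic aromatic bromination; C5 is para to the free hydroxyl and ortho to the ether, while C3 is flanked by both oxygens, so bromine should enter at C5. Benzylating first avoids the C3/C5 mixture and the dibromination expected of the free resorcinol.

Step 3
Reactants: 4 1-[4-(benzyloxy)-5-bromo-2-hydroxyphenyl]ethanone
Product: 6 7-(benzyloxy)-6-bromo-4H-chromen-4-one, via enaminone 5 (not isolated)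
Conditions: Me2NCH(OMe)2, toluene, 100 °C; evaporate; conc. HCl, CH2Cl2, rt
Reagents that add atoms: N,N-dimethylformamide dimethyl acetal, COC(OC)N(C)C
Why: Condensation of the methyl ketone with the amide acetal gives the enaminone 5; acid then triggers oxa-Michael addition of the phenol and loss of dimethylamine (enaminone route to chromones).

Step 4
Reactants: 6 7-(benzyloxy)-6-bromo-4H-chromen-4-one; 7 3,4,5-trimethoxyphenylboronic acid
Product: 8 (2S)-7-(benzyloxy)-6-bromo-2-(3,4,5-trimethoxyphenyl)chroman-4-one
Conditions: Pd(OCOCF3)2 (5 mol%), (R)-4-tert-butyl-2-(pyridin-2-yl)-4,5-dihydrooxazole (6 mol%), NH4PF6 (30 mol%), H2O (5 equiv), 7 (2 equiv), ClCH2CH2Cl, 60 °C, under air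
Reagents that add atoms: none
Why: Enantioselective conjugate addition of an arylboronic acid to a chromone under divalent palladium: transmetalation, insertion of C2=C3 into the aryl–Pd bond, protonolysis of the enolate. The tert-butyl group of the ligand shields one face in the insertion and so sets C2; the metal stays divalent, so the C–Br bond should not be touched.

Step 5
Reactants: 8 (2S)-7-(benzyloxy)-6-bromo-2-(3,4,5-trimethoxyphenyl)chroman-4-one
Product: 11 methyl (2S,3S)-6-(benzyloxy)-5-bromo-2-(3,4,5-trimethoxyphenyl)-2,3-dihydro-1-benzofuran-3-carboxylate, via enol ether 9 (not isolated), via iodane ketal 10 (not isolated)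
Conditions: PhI(OAc)2 (1.2 equiv), conc. H2SO4 (0.5 equiv), HC(OMe)3, 0 °C to rt
Reagents that add atoms: trimethyl orthoformate, COC(OC)OC
Why: Acid and orthoformate convert 8 into the enol ether 9; the electrophilic trivalent iodine reagent then bonds to C3 on the face away from the pseudo-equatorial C2 aryl group while methanol caps C4, which gives the 2,3-trans ketal 10 with iodine equatorial. In 10 the C4–C4a bond is antiperiplanar to C3–I, so as iodobenzene departs the ring A carbon C4a shifts from C4 to C3 through a bridged arenium transition state, forming C3–C3a with inversion at C3; the dimethoxycarbenium ion left at the old C4 gives up a methyl group to acetate and becomes the ester. The closest known reaction type is the oxidative 1,2-aryl rearrangement of aryl ketones and of flavanones with trivalent iodine or Tl(NO3)3 in orthoformate. The dihydrofuran closes by contraction, not by cyclisation: O1, C2, C3 and the arene are already connected, and the shift (formally ipso attack giving a spiro three-membered arenium ion that reopens) turns the six-membered ring into the five-membered one. C3 is the new stereocentre and is controlled by C2: iodine enters trans to the aryl group and is replaced with inversion, so the ester carbon ends trans to the aryl group (3S), an outcome that the enolisable ester also favours thermodynamically; C2 itself is not touched. The step needs ring A migration to win over migration of the C2 aryl group, loss of H-2 towards the flavone and methanolysis of the C–I bond. The benzyloxy oxygen para and O1 ortho to C4a make that carbon the best migrating terminus, the diequatorial conformer of 10 places only C4a among the carbon groups anti to the leaving group, and the bromine meta to C4a should cost little.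

Step 6
Reactants: 11 methyl (2S,3S)-6-(benzyloxy)-5-bromo-2-(3,4,5-trimethoxyphenyl)-2,3-dihydro-1-benzofuran-3-carboxylate
Product: 12 [(2S,3R)-6-(benzyloxy)-5-bromo-2-(3,4,5-trimethoxyphenyl)-2,3-dihydro-1-benzofuran-3-yl]methanol
Conditions: i-Bu2AlH (2.5 equiv), CH2Cl2, −78 to 0 °C; aq. KNaC4H4O6 (potassium sodium tartrate)
Reagents that add atoms: none
Why: Hydride reduction of an ester to the primary alcohol; a Lewis-acidic, non-basic hydride at low temperature avoids E1cB opening of the ring through the ester enolate and leaves the C–Br bond alone. No stereocentre reacts (the C3 letter changes by priority only).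

Step 7
Reactants: 12 [(2S,3R)-6-(benzyloxy)-5-bromo-2-(3,4,5-trimethoxyphenyl)-2,3-dihydro-1-benzofuran-3-yl]methanol
Product: 13 [(2S,3R)-6-(benzyloxy)-5-bromo-2-(3,4,5-trimethoxyphenyl)-2,3-dihydro-1-benzofuran-3-yl]methyl 4-methylbenzenesulfonate
Conditions: TsCl (1.3 equiv), Et3N, DMAP (cat.), CH2Cl2, 0 °C to rt
Reagents that add atoms: 4-toluenesulfonyl chloride, Cc1ccc(S(=O)(=O)Cl)cc1
Why: Sulfonylation of an unhindered primary alcohol; the conditions are too mild to affect C2 or C3.

Step 8
Reactants: 13 [(2S,3R)-6-(benzyloxy)-5-bromo-2-(3,4,5-trimethoxyphenyl)-2,3-dihydro-1-benzofuran-3-yl]methyl 4-methylbenzenesulfonate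
Product: 14 (2S,3S)-6-(benzyloxy)-5-bromo-3-methyl-2-(3,4,5-trimethoxyphenyl)-2,3-dihydro-1-benzofuran
Conditions: LiEt3BH (3 equiv), THF, 0 °C to rt
Reagents that add atoms: none
Why: SN2 displacement of a primary tosylate by the most nucleophilic common hydride donor, which favours substitution over elimination; the aryl bromide and the benzyl ether are inert, and the reacting carbon is not stereogenic.

Step 9
Reactants: 14 (2S,3S)-6-(benzyloxy)-5-bromo-3-methyl-2-(3,4,5-trimethoxyphenyl)-2,3-dihydro-1-benzofuran; 15 allyltributylstannane
Product: 16 (2S,3S)-5-allyl-6-(benzyloxy)-3-methyl-2-(3,4,5-trimethoxyphenyl)-2,3-dihydro-1-benzofuran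
Conditions: Pd(PPh3)4 (5 mol%), 15 (1.5 equiv), toluene, 110 °C
Reagents that add atoms: none
Why: Stille coupling: oxidative addition of zerovalent palladium into C5–Br, allyl transfer from tin, reductive elimination. The conditions are neutral, so neither stereocentre is at risk.

Step 10
Reactants: 16 (2S,3S)-5-allyl-6-(benzyloxy)-3-methyl-2-(3,4,5-trimethoxyphenyl)-2,3-dihydro-1-benzofuran
Product: 17 (2S,3S)-5-allyl-3-methyl-2-(3,4,5-trimethoxyphenyl)-2,3-dihydro-1-benzofuran-6-ol
Conditions: BCl3 (2 equiv), C6HMe5 (3 equiv), CH2Cl2, −78 °C; MeOH quench
Reagents that add atoms: none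
Why: Lewis-acid debenzylation with a cation scavenger: BCl3 activates the benzyl ether and pentamethylbenzene takes up the benzyl cation by Friedel–Crafts alkylation. At −78 °C the alkene and the methyl ethers should be spared, whereas hydrogenolysis would reduce the allyl group.

Step 11
Reactants: 17 (2S,3S)-5-allyl-3-methyl-2-(3,4,5-trimethoxyphenyl)-2,3-dihydro-1-benzofuran-6-ol
Product: 18 (2S,3S,5S)-5-allyl-5-hydroxy-3-methyl-2-(3,4,5-trimethoxyphenyl)-2,3-dihydro-1-benzofuran-6(5H)-one
Conditions: IBX (1.2 equiv), DMF, rt, dark; H2O then aq. NaHCO3; chromatography on SiO2 (separation of the C5 diastereomers)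
Reagents that add atoms: 2-iodoxybenzoic acid, O=C1OI(=O)(O)c2ccccc12
Why: Hydroxylative phenol dearomatisation: the phenol oxygen binds to pentavalent iodine and an iodyl oxygen is passed within the complex to an ortho carbon, which limits attack to C5 or C7; C5 is para to O1 and alkyl-substituted and should be preferred. The new centre C5 forms without facial bias, so both configurations are expected and the 5S diastereomer 18 is isolated by chromatography.

Step 12
Reactants: 18 (2S,3S,5S)-5-allyl-5-hydroxy-3-methyl-2-(3,4,5-trimethoxyphenyl)-2,3-dihydro-1-benzofuran-6(5H)-one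
Product: 19 (2S,3S,5S)-5-allyl-5-methoxy-3-methyl-2-(3,4,5-trimethoxyphenyl)-2,3-dihydro-1-benzofuran-6(5H)-one
Conditions: MeI (10 equiv), Ag2O (3 equiv), CaSO4, MeCN, rt, dark
Reagents that add atoms: iodomethane, CI
Why: Purdie methylation of the relatively acidic ketol hydroxyl under near-neutral conditions; only the O–H bond reacts, so the C5 configuration is carried over unchanged.

## Compound list

1 | 2,4-dihydroxyacetophenone | CC(=O)c1ccc(O)cc1O | starting material
2 | benzyl bromide | BrCc1ccccc1 | starting material
3 | 1-[4-(benzyloxy)-2-hydroxyphenyl]ethanone | CC(=O)c1ccc(OCc2ccccc2)cc1O | intermediate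
4 | 1-[4-(benzyloxy)-5-bromo-2-hydroxyphenyl]ethanone | CC(=O)c1cc(Br)c(OCc2ccccc2)cc1O | intermediate
5 | (E)-1-[4-(benzyloxy)-5-bromo-2-hydroxyphenyl]-3-(dimethylamino)prop-2-en-1-one | CN(C)/C=C/C(=O)c1cc(Br)c(OCc2ccccc2)cc1O | intermediate
6 | 7-(benzyloxy)-6-bromo-4H-chromen-4-one | O=c1ccoc2cc(OCc3ccccc3)c(Br)cc12 | intermediate
7 | 3,4,5-trimethoxyphenylboronic acid | COc1cc(B(O)O)cc(OC)c1OC | starting material
8 | (2S)-7-(benzyloxy)-6-bromo-2-(3,4,5-trimethoxyphenyl)chroman-4-one | O=C1C[C@@H](c2cc(OC)c(OC)c(OC)c2)Oc2cc(OCc3ccccc3)c(Br)cc12 | intermediate
9 | (2S)-7-(benzyloxy)-6-bromo-4-methoxy-2-(3,4,5-trimethoxyphenyl)-2H-chromene | COC1=C[C@@H](c2cc(OC)c(OC)c(OC)c2)Oc2cc(OCc3ccccc3)c(Br)cc12 | intermediate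
10 | (2R,3R)-3-[acetoxy(phenyl)-λ3-iodanyl]-7-(benzyloxy)-6-bromo-4,4-dimethoxy-2-(3,4,5-trimethoxyphenyl)chromane, iodine trans to the aryl group, C2 arranged in space as in 8 (letter changed by priority only) | COC1(OC)[C@H](I(OC(C)=O)c2ccccc2)[C@@H](c2cc(OC)c(OC)c(OC)c2)Oc2cc(OCc3ccccc3)c(Br)cc12 | intermediate
11 | methyl (2S,3S)-6-(benzyloxy)-5-bromo-2-(3,4,5-trimethoxyphenyl)-2,3-dihydro-1-benzofuran-3-carboxylate | Brc1cc2c(cc1OCc1ccccc1)O[C@H](c1cc(OC)c(OC)c(OC)c1)[C@H]2C(=O)OC | intermediate
12 | [(2S,3R)-6-(benzyloxy)-5-bromo-2-(3,4,5-trimethoxyphenyl)-2,3-dihydro-1-benzofuran-3-yl]methanol | Brc1cc2c(cc1OCc1ccccc1)O[C@H](c1cc(OC)c(OC)c(OC)c1)[C@H]2CO | intermediate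
13 | [(2S,3R)-6-(benzyloxy)-5-bromo-2-(3,4,5-trimethoxyphenyl)-2,3-dihydro-1-benzofuran-3-yl]methyl 4-methylbenzenesulfonate | Brc1cc2c(cc1OCc1ccccc1)O[C@H](c1cc(OC)c(OC)c(OC)c1)[C@H]2COS(=O)(=O)c1ccc(C)cc1 | intermediate
14 | (2S,3S)-6-(benzyloxy)-5-bromo-3-methyl-2-(3,4,5-trimethoxyphenyl)-2,3-dihydro-1-benzofuran | Brc1cc2c(cc1OCc1ccccc1)O[C@H](c1cc(OC)c(OC)c(OC)c1)[C@H]2C | intermediate
15 | allyltributylstannane | C=CC[Sn](CCCC)(CCCC)CCCC | starting material
16 | (2S,3S)-5-allyl-6-(benzyloxy)-3-methyl-2-(3,4,5-trimethoxyphenyl)-2,3-dihydro-1-benzofuran | C=CCc1cc2c(cc1OCc1ccccc1)O[C@H](c1cc(OC)c(OC)c(OC)c1)[C@H]2C | intermediate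
17 | (2S,3S)-5-allyl-3-methyl-2-(3,4,5-trimethoxyphenyl)-2,3-dihydro-1-benzofuran-6-ol | C=CCc1cc2c(cc1O)O[C@H](c1cc(OC)c(OC)c(OC)c1)[C@H]2C | intermediate
18 | (2S,3S,5S)-5-allyl-5-hydroxy-3-methyl-2-(3,4,5-trimethoxyphenyl)-2,3-dihydro-1-benzofuran-6(5H)-one | C=CC[C@]1(O)C=C2C(=CC1=O)O[C@H](c1cc(OC)c(OC)c(OC)c1)[C@H]2C | intermediate
19 | (2S,3S,5S)-5-allyl-5-methoxy-3-methyl-2-(3,4,5-trimethoxyphenyl)-2,3-dihydro-1-benzofuran-6(5H)-one | C=CC[C@]1(OC)C=C2C(=CC1=O)O[C@H](c1cc(OC)c(OC)c(OC)c1)[C@H]2C | target

## Step count and least certain steps

Total: 12 steps. Longest linear sequence: 12 steps (1 to 19); 2, 7 and 15 enter as purchased reagents.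

Key step (step 5). The C3 iodane may leave by other routes: loss of H-2 towards the flavone, migration of the C2 aryl group, or methanolysis of the C–I bond. Acid may also reopen the pyranone before ketalisation and erode C2, and the activated iodine reagent may attack the electron-rich trimethoxyphenyl ring. The fallback reaches the same bond by a Wolff ring contraction and sets out from 8. Condensation with Me2NCH(OMe)2 would give the 3-(dimethylaminomethylidene) ketone F1. Diazo transfer with tosyl azide would give the 3-diazo ketone F2. Irradiation at 365 nm in MeOH would move C4a to the carbene carbon and trap the ketene as the methyl ester, expected largely as the cis ester F3 because the proton arrives anti to the aryl group. Brief treatment with catalytic NaOMe in MeOH would settle C3 trans, and the sequence comes back at 11.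

Step 11. Oxygen may be transferred to C7 instead of C5 (leading on to a quinone), the dienone may dimerise by cycloaddition, and the lack of facial control means that about half of the material is expected with the wrong C5 configuration. The fallback is a Wessely acetoxylation, which also prefers the alkyl-bearing ortho carbon, and sets out from 17. Pb(OAc)4 in AcOH/CH2Cl2 at 0 °C would give the quinol acetate F4 as both C5 epimers. Methanolysis with catalytic K2CO3 in MeOH at 0 °C would release 18 together with its 5R epimer F5, which are separated on SiO2. F5 could be reduced back to 17 with Zn in AcOH and resubmitted. The fallback comes back at 18.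

Step 12. Alkylation of the hindered tertiary hydroxyl may be slow, and forcing it invites a ketol shift or migration of the allyl group. The fallback forms the C5–OCH3 bond directly and sets out from 17. Oxidation with PhI(OAc)2 in MeOH at −20 °C would let methanol attack the activated phenol at C5 and give 19 together with its C5 epimer F6, to be separated. It comes back at 19. Attack of methanol at C3a is the risk accepted there.

Step 4. Insertion into the electron-rich chromone may be slow, the boronic acid may deborylate or homocouple, zerovalent palladium formed on the way may insert into the C–Br bond, and the face selection may be low or of the wrong sense. The fallback is a resolution and sets out from 4. Claisen–Schmidt condensation with 3,4,5-trimethoxybenzaldehyde (KOH, EtOH) would give the chalcone F7. Cyclisation (NaOAc, EtOH, reflux) would give the racemic flavanone F8. Asymmetric transfer hydrogenation with RuCl(p-cymene)[(R,R)-TsDPEN] in HCO2H/Et3N is expected to reduce the (2R) enantiomer to the cis alcohol F9 and leave the (2S) ketone, so it comes back at 8, at the cost of half the material.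

Step 10. The Lewis acid may ionise the benzylic C2–O1 bond (epimerisation or ring opening), remove a methyl ether, or promote addition of the freed phenol to the allyl group. The fallback changes the way the allyl group is introduced and sets out from 14. Hydrogenolysis (H2, Pd/C (10%), Et3N, EtOAc) would remove benzyl and bromine together and give the phenol F10. Allyl bromide with K2CO3 in acetone would give the allyl ether F11. Claisen rearrangement (PhNEt2, 190 °C) should place the allyl group mainly at C5, para to O1, so it comes back at 17.

## Further compounds

F1 | step 5 | (2R)-7-(benzyloxy)-6-bromo-3-[(dimethylamino)methylidene]-2-(3,4,5-trimethoxyphenyl)chroman-4-one, C2 arranged in space as in 8 | CN(C)C=C1C(=O)c2cc(Br)c(OCc3ccccc3)cc2O[C@@H]1c1cc(OC)c(OC)c(OC)c1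
F2 | step 5 | (2R)-7-(benzyloxy)-6-bromo-3-diazo-2-(3,4,5-trimethoxyphenyl)chroman-4-one, C2 arranged in space as in 8 | [N-]=[N+]=C1C(=O)c2cc(Br)c(OCc3ccccc3)cc2O[C@@H]1c1cc(OC)c(OC)c(OC)c1
F3 | step 5 | methyl (2S,3R)-6-(benzyloxy)-5-bromo-2-(3,4,5-trimethoxyphenyl)-2,3-dihydro-1-benzofuran-3-carboxylate, cis isomer of 11 | Brc1cc2c(cc1OCc1ccccc1)O[C@H](c1cc(OC)c(OC)c(OC)c1)[C@@H]2C(=O)OC
F4 | step 11 | (2S,3S)-5-allyl-3-methyl-6-oxo-2-(3,4,5-trimethoxyphenyl)-2,3,5,6-tetrahydro-1-benzofuran-5-yl acetate, both C5 epimers | C=CCC1(OC(C)=O)C=C2C(=CC1=O)O[C@H](c1cc(OC)c(OC)c(OC)c1)[C@H]2C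
F5 | step 11 | (2S,3S,5R)-5-allyl-5-hydroxy-3-methyl-2-(3,4,5-trimethoxyphenyl)-2,3-dihydro-1-benzofuran-6(5H)-one, C5 epimer of 18 | C=CC[C@@]1(O)C=C2C(=CC1=O)O[C@H](c1cc(OC)c(OC)c(OC)c1)[C@H]2C
F6 | step 12 | (2S,3S,5R)-5-allyl-5-methoxy-3-methyl-2-(3,4,5-trimethoxyphenyl)-2,3-dihydro-1-benzofuran-6(5H)-one, C5 epimer of 19 | C=CC[C@@]1(OC)C=C2C(=CC1=O)O[C@H](c1cc(OC)c(OC)c(OC)c1)[C@H]2C
F7 | step 4 | (E)-1-[4-(benzyloxy)-5-bromo-2-hydroxyphenyl]-3-(3,4,5-trimethoxyphenyl)prop-2-en-1-one | COc1cc(/C=C/C(=O)c2cc(Br)c(OCc3ccccc3)cc2O)cc(OC)c1OC
F8 | step 4 | racemic 7-(benzyloxy)-6-bromo-2-(3,4,5-trimethoxyphenyl)chroman-4-one | O=C1CC(c2cc(OC)c(OC)c(OC)c2)Oc2cc(OCc3ccccc3)c(Br)cc12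
F9 | step 4 | (2R,4R)-7-(benzyloxy)-6-bromo-2-(3,4,5-trimethoxyphenyl)chroman-4-ol | O[C@@H]1C[C@H](c2cc(OC)c(OC)c(OC)c2)Oc2cc(OCc3ccccc3)c(Br)cc12
F10 | step 10 | (2S,3S)-3-methyl-2-(3,4,5-trimethoxyphenyl)-2,3-dihydro-1-benzofuran-6-ol | Oc1ccc2c(c1)O[C@H](c1cc(OC)c(OC)c(OC)c1)[C@H]2C
F11 | step 10 | (2S,3S)-6-(allyloxy)-3-methyl-2-(3,4,5-trimethoxyphenyl)-2,3-dihydro-1-benzofuran | C=CCOc1ccc2c(c1)O[C@H](c1cc(OC)c(OC)c(OC)c1)[C@H]2C
A1 | alternative 1 | (8S,9S)-9-(tert-butyldimethylsilyloxy)-7-diazo-4-methoxy-8-methyl-9-(3,4,5-trimethoxyphenyl)nona-1,4-dien-6-one | C=CCC(OC)=CC(=O)C(=[N+]=[N-])[C@H](C)[C@H](O[Si](C)(C)C(C)(C)C)c1cc(OC)c(OC)c(OC)c1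
A2 | alternative 1 | ethoxyethyne | C#COCC
A3 | alternative 1 | (6S)-6-allyl-3-ethoxy-6-methoxy-4-[(1S,2S)-2-(tert-butyldimethylsilyloxy)-1-methyl-2-(3,4,5-trimethoxyphenyl)ethyl]cyclohexa-2,4-dienone | C=CC[C@]1(OC)C=C([C@H](C)[C@H](O[Si](C)(C)C(C)(C)C)c2cc(OC)c(OC)c(OC)c2)C(OCC)=CC1=O
A4 | alternative 2 | 4-allyl-6-ethylidene-3-(triisopropylsilyloxy)cyclohexa-2,4-dien-1-one | CC=C1C=C(CC=C)C(O[Si](C(C)C)(C(C)C)C(C)C)=CC1=O
A5 | alternative 2 | trans-2,5-dimethyl-1-(3,4,5-trimethoxybenzyl)thiolan-1-ium bromide, one enantiomer, hand not drawn | CC1CCC(C)[S+]1Cc1cc(OC)c(OC)c(OC)c1.[Br-]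
A6 | alternative 2 | (2S,3S)-5-allyl-3-methyl-6-(triisopropylsilyloxy)-2-(3,4,5-trimethoxyphenyl)-2,3-dihydro-1-benzofuran | C=CCc1cc2c(cc1O[Si](C(C)C)(C(C)C)C(C)C)O[C@H](c1cc(OC)c(OC)c(OC)c1)[C@H]2C
A7 | alternative 3 | 3-[(2S,3S)-6-hydroxy-3-methyl-2-(3,4,5-trimethoxyphenyl)-2,3-dihydro-1-benzofuran-5-yl]propanoic acid | OC(=O)CCc1cc2c(cc1O)O[C@H](c1cc(OC)c(OC)c(OC)c1)[C@H]2C
A8 | alternative 3 | (2S,3S)-3-methyl-2-(3,4,5-trimethoxyphenyl)-2,3-dihydrospiro[1-benzofuran-5,2'-oxolane]-5',6-dione, spiro centre S, lactone oxygen in the place of the methoxy oxygen of 19 | O=C1CC[C@]2(O1)C=C3C(=CC2=O)O[C@H](c1cc(OC)c(OC)c(OC)c1)[C@H]3C
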